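## Retrosynthetic overview

1. Prinsepiol 17 comes from tetrabenzyl ether 16 and that from bicyclic lactone 14; after the key step only C8=O → CH2 (via the lactol) and O-debenzylation remain.
2. Key disconnection: bonds C1–C2 and C4–C5 of ring C1–C2–O3–C4–C5, made together by [3+2] cycloaddition of the carbonyl ylide ArCH=O(+)–CH2(−) (13) to the ene-diol C=C of butenolide 9.
3. Enabling feature: each tetrahydrofuran ring is an ArCH–O–CH2 triad (C2–O3–C4, C6–O7–C8) bridging the vicinal carbinol carbons C1 and C5. C1–C5 with its two oxygens is an ene-diol, which is stable and polarised as an aci-reductone once C8 is raised to the lactone level.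
4. Butenolide 9 (ring C5–C6–O7–C8–C1, formed first) comes from Dieckmann cyclisation of the (benzyloxy)acetate of mandelate 5; the C6 stereocentre comes from asymmetric transfer hydrogenation of keto ester 4.
5. Ylide precursor 12 comes from aldehyde 10 and (trimethylsilyl)methanol 11. Ring order: butenolide ring in step 4, second ring in step 7.

Key step: step 7

Remark: compounds 1, 2, 6, 10 and 11 are taken as commercial; locants in the overview are those of 3,7-dioxabicyclo[3.3.0]octane (C1/C5 carbinol ring-fusion carbons, C2/C6 aryl-bearing, C4/C8 methylene).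

## Route

Step 1
Reactants: 1 1-(benzyloxy)-4-bromo-2-methoxybenzene; 2 dimethyl oxalate
Product: 4 methyl 2-[4-(benzyloxy)-3-methoxyphenyl]-2-oxoacetate, via arylmagnesium bromide 3 (not isolated)
Conditions: Mg, THF, rt; then 2 (3 equiv), THF, −78 °C; aq. HCl
Reagents that add atoms: none
Why: Grignard mono-acylation of a dialkyl oxalate used in excess at low temperature should stop at the α-keto ester, because the tetrahedral magnesium alkoxide persists until work-up.

Step 2
Reactants: 4
Product: 5 methyl (2R)-2-[4-(benzyloxy)-3-methoxyphenyl]-2-hydroxyacetate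
Conditions: RuCl(p-cymene)[(S,S)-TsDPEN] (cat.), HCO2H–Et3N, DMF, rt
Reagents that add atoms: none
Why: Asymmetric transfer hydrogenation of an aryl α-keto ester (ruthenium–diamine bifunctional catalysis) should deliver hydride to one carbonyl face and set C2 as R, the catalyst antipode being chosen accordingly.

Step 3
Reactants: 5; 6 (benzyloxy)acetyl chloride
Product: 7 methyl (2R)-2-{[(benzyloxy)acetyl]oxy}-2-[4-(benzyloxy)-3-methoxyphenyl]acetate
Conditions: pyridine, DMAP (cat.), CH2Cl2, 0 °C
Reagents that add atoms: none
Why: O-Acylation of the secondary alcohol by an acid chloride under weakly basic conditions should leave the stereocentre untouched.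

Step 4
Reactants: 7
Product: 8 (5R)-3-(benzyloxy)-5-[4-(benzyloxy)-3-methoxyphenyl]-4-hydroxyfuran-2(5H)-one
Conditions: LiN(SiMe3)2 (2.2 equiv), THF, −78 °C; aq. HCl
Reagents that add atoms: none
Why: Dieckmann condensation, in which the enolate of the (benzyloxy)acetyl group attacks the methyl ester (5-exo-trig) and the acidic tetronic acid is held as its enolate, should carry the C5 stereocentre through unchanged at low temperature with the hindered amide base.

Step 5
Reactants: 8
Product: 9 (5R)-3,4-bis(benzyloxy)-5-[4-(benzyloxy)-3-methoxyphenyl]furan-2(5H)-one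
Conditions: BnOH, PPh3, DIAD, THF, 0 °C
Reagents that add atoms: benzyl alcohol OCc1ccccc1
Why: Mitsunobu O-alkylation of the acidic vinylogous-acid hydroxyl runs under neutral conditions, which avoids base-mediated epimerisation at C5 and C-alkylation at C3.

Step 6
Reactants: 10 4-(benzyloxy)-3-methoxybenzaldehyde; 11 (trimethylsilyl)methanol
Product: 12 1-(benzyloxy)-4-{chloro[(trimethylsilyl)methoxy]methyl}-2-methoxybenzene (racemic)
Conditions: HCl (gas), CaCl2, CH2Cl2, −20 °C; used crude as a solution
Reagents that add atoms: hydrogen chloride Cl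
Why: Classical α-chloro ether formation from aldehyde, alcohol and HCl (hemiacetal, then chloride substitution) should give the ylide precursor, whose C–Cl stereocentre is lost in the next step.

Step 7
Reactants: 9; 12
Product: 14 (3R,3aS,6R,6aS)-3a,6a-bis(benzyloxy)-3,6-bis[4-(benzyloxy)-3-methoxyphenyl]tetrahydro-1H,3H-furo[3,4-c]furan-1-one, via carbonyl ylide 13 (not isolated)
Conditions: CsF, MeCN, 0 °C to rt; 12 (3 equiv) added slowly
Reagents that add atoms: none
Why: Proposed new method: fluoride attacks silicon of 12 (1,3-elimination of Me3SiF and chloride) to give the non-stabilised carbonyl ylide 13, which adds as the 4π component across C3=C4 of 9 in a concerted suprafacial [3+2] cycloaddition; the closest known reaction type is the CsF-induced generation of such ylides from α-chloroalkyl silylmethyl ethers and their cycloaddition to acrylates, fumarates and maleimides, which has not been shown for a tetrasubstituted ene-diol diether. The one ring closed, tetrahydrofuran O5–C4–C3a–C6a–C6, forms by [3+2] closure with both new bonds (C4–C3a and C6–C6a) made on the same alkene face, so the ring fusion is necessarily cis and the two benzyloxy groups end up syn. Regiochemistry is secured by matched polarisation: the lactone carbonyl makes C4 of 9 the electrophilic and C3 the nucleophilic end of a push–pull alkene, while in 13 the CH2 terminus carries the carbanion character and the aryl-conjugated carbon the oxocarbenium character, so CH2 should bond to C4 and ArCH to C3. The absolute configuration of C3a and C6a follows from attack on the face anti to the C5 aryl group of 9, the one existing stereocentre. C6 is set by the approach of the E-configured ylide, whose aryl group should avoid the exocyclic lactone oxygen and lie over the small C3–O substituent, placing it cis to the 6a-benzyloxy group (exo aryl). The step therefore needs regio-, π-facial and exo selectivity and survival of the C5–H stereocentre, the last being helped by the vinylogous-carbonate character of 9, which lowers the C5–H acidity, and by keeping the fluoride heterogeneous and cold.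

Step 8
Reactants: 14
Product: 15 (3R,3aS,6R,6aS)-3a,6a-bis(benzyloxy)-3,6-bis[4-(benzyloxy)-3-methoxyphenyl]tetrahydro-1H,3H-furo[3,4-c]furan-1-ol (anomeric mixture at C1)
Conditions: i-Bu2AlH, CH2Cl2, −78 °C
Reagents that add atoms: none
Why: Partial reduction of the γ-lactone should stop at the lactol because the aluminium hemiacetal is stable at low temperature; the new C1 centre is an anomeric mixture that is removed in step 9.

Step 9
Reactants: 15
Product: 16 (1S,2R,5S,6R)-1,5-bis(benzyloxy)-2,6-bis[4-(benzyloxy)-3-methoxyphenyl]-3,7-dioxabicyclo[3.3.0]octane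
Conditions: Et3SiH, BF3·OEt2, CH2Cl2, −78 °C
Reagents that add atoms: none
Why: Ionic reduction of the lactol, in which the cyclic oxocarbenium ion at the lactol carbon is trapped by silane hydride, creates no stereocentre.

Step 10
Reactants: 16
Product: 17 prinsepiol, (1S,2R,5S,6R)-2,6-bis(4-hydroxy-3-methoxyphenyl)-3,7-dioxabicyclo[3.3.0]octane-1,5-diol
Conditions: H2 (1 atm), Pd(OH)2/C, NaHCO3, EtOAc–MeOH, rt
Reagents that add atoms: none
Why: Hydrogenolysis of the four O-benzyl groups should be selective because unhindered PhCH2–O bonds cleave faster than the ring ArCH–O bonds under buffered conditions, and no stereocentre is touched.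

## Compound list

1 | 1-(benzyloxy)-4-bromo-2-methoxybenzene | COc1cc(Br)ccc1OCc1ccccc1 | starting material
2 | dimethyl oxalate | COC(=O)C(=O)OC | starting material
3 | [4-(benzyloxy)-3-methoxyphenyl]magnesium bromide | COc1cc([Mg]Br)ccc1OCc1ccccc1 | intermediate
4 | methyl 2-[4-(benzyloxy)-3-methoxyphenyl]-2-oxoacetate | COC(=O)C(=O)c1ccc(OCc2ccccc2)c(OC)c1 | intermediate
5 | methyl (2R)-2-[4-(benzyloxy)-3-methoxyphenyl]-2-hydroxyacetate | COC(=O)[C@H](O)c1ccc(OCc2ccccc2)c(OC)c1 | intermediate
6 | (benzyloxy)acetyl chloride | O=C(Cl)COCc1ccccc1 | starting material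
7 | methyl (2R)-2-{[(benzyloxy)acetyl]oxy}-2-[4-(benzyloxy)-3-methoxyphenyl]acetate | COC(=O)[C@H](OC(=O)COCc1ccccc1)c1ccc(OCc2ccccc2)c(OC)c1 | intermediate
8 | (5R)-3-(benzyloxy)-5-[4-(benzyloxy)-3-methoxyphenyl]-4-hydroxyfuran-2(5H)-one | O=C1O[C@H](c2ccc(OCc3ccccc3)c(OC)c2)C(O)=C1OCc1ccccc1 | intermediate
9 | (5R)-3,4-bis(benzyloxy)-5-[4-(benzyloxy)-3-methoxyphenyl]furan-2(5H)-one | O=C1O[C@H](c2ccc(OCc3ccccc3)c(OC)c2)C(OCc2ccccc2)=C1OCc1ccccc1 | intermediate
10 | 4-(benzyloxy)-3-methoxybenzaldehyde | COc1cc(C=O)ccc1OCc1ccccc1 | starting material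
11 | (trimethylsilyl)methanol | C[Si](C)(C)CO | starting material
12 | 1-(benzyloxy)-4-{chloro[(trimethylsilyl)methoxy]methyl}-2-methoxybenzene (racemic) | COc1cc(C(Cl)OC[Si](C)(C)C)ccc1OCc1ccccc1 | intermediate
13 | (E)-carbonyl ylide from 12, [4-(benzyloxy)-3-methoxybenzylidene]oxonium methylide | COc1cc(/C=[O+]/[CH2-])ccc1OCc1ccccc1 | intermediate
14 | (3R,3aS,6R,6aS)-3a,6a-bis(benzyloxy)-3,6-bis[4-(benzyloxy)-3-methoxyphenyl]tetrahydro-1H,3H-furo[3,4-c]furan-1-one | COc1cc([C@H]2OC[C@]3(OCc4ccccc4)[C@@H](c4ccc(OCc5ccccc5)c(OC)c4)OC(=O)[C@]23OCc2ccccc2)ccc1OCc1ccccc1 | intermediate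
15 | (3R,3aS,6R,6aS)-3a,6a-bis(benzyloxy)-3,6-bis[4-(benzyloxy)-3-methoxyphenyl]tetrahydro-1H,3H-furo[3,4-c]furan-1-ol (anomeric mixture) | COc1cc([C@H]2OC[C@]3(OCc4ccccc4)[C@@H](c4ccc(OCc5ccccc5)c(OC)c4)OC(O)[C@]23OCc2ccccc2)ccc1OCc1ccccc1 | intermediate
16 | (1S,2R,5S,6R)-1,5-bis(benzyloxy)-2,6-bis[4-(benzyloxy)-3-methoxyphenyl]-3,7-dioxabicyclo[3.3.0]octane | COc1cc([C@H]2OC[C@]3(OCc4ccccc4)[C@@H](c4ccc(OCc5ccccc5)c(OC)c4)OC[C@]23OCc2ccccc2)ccc1OCc1ccccc1 | intermediate
17 | prinsepiol, (1S,2R,5S,6R)-2,6-bis(4-hydroxy-3-methoxyphenyl)-3,7-dioxabicyclo[3.3.0]octane-1,5-diol | COc1cc([C@H]2OC[C@]3(O)[C@@H](c4ccc(O)c(OC)c4)OC[C@]23O)ccc1O | target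

## Step count and risks

Total step count: 10. Longest linear sequence: 9 (steps 1, 2, 3, 4, 5, 7, 8, 9, 10).

Steps most likely to fail:

1. Step 7 (Proposed new method). Three processes may defeat it. The cycloaddition may be too slow at the tetrasubstituted, donor-substituted alkene, so that the ylide closes to the oxirane or oligomerises. Fluoride or the ylide may deprotonate C5 of 9 and erode optical purity. A competing endo approach would give the C6 epimer. The fallback sets out from 9 and 10 and uses the neutral, known three-component variant. Rh2(OAc)4-catalysed decomposition of 2,2,2-trichloroethyl diazoacetate in the presence of 10 and 9 (CH2Cl2, rt, slow addition) forms an ester-stabilised carbonyl ylide from the rhodium carbenoid and the aldehyde oxygen. Its cycloaddition, with the same polarisation logic, should give trichloroethyl ester cycloadduct F1. Zn/AcOH should unmask carboxylic acid F2. Coupling with 1-hydroxypyridine-2-thione (DCC) should give Barton ester F3, and photolysis with t-BuSH (Barton reductive decarboxylation) replaces the carboxyl group by hydrogen. The fallback returns to the route at 14.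

2. Step 9. The Lewis acid may ionise the electron-rich benzylic C–O bonds (C3–O2, C6–O5) in competition with the lactol, causing ring opening, epimerisation or over-reduction. The fallback sets out from 14. LiBH4 (THF) should reduce the lactone to diol F4, and TsCl/pyridine should sulfonylate the primary hydroxyl selectively to give primary monotosylate F5. NaH (THF) should then close the ring by intramolecular Williamson etherification (5-exo-tet); the benzylic alkoxide is the nucleophile, so the benzylic carbon keeps its configuration. The fallback returns to the route at 16.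

3. Step 10. Hydrogenolytic opening of the ring benzylic C–O bonds may compete with the slower cleavage of the two hindered tertiary benzyl ethers. The fallback sets out from 16 and replaces surface hydrogenolysis by single-electron reductive debenzylation with LiC10H8 (lithium naphthalenide, THF, −78 °C). The unsubstituted benzyl groups should accept the electron more readily than the dialkoxyaryl rings. It gives 17 directly and makes no new compound.

## Further compounds

F1 | step 7 | 2,2,2-trichloroethyl ester of the 4-carboxy derivative of 14 (epimers at C4) | COc1cc([C@H]2OC(C(=O)OCC(Cl)(Cl)Cl)[C@]3(OCc4ccccc4)[C@@H](c4ccc(OCc5ccccc5)c(OC)c4)OC(=O)[C@]23OCc2ccccc2)ccc1OCc1ccccc1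
F2 | step 7 | 4-carboxylic acid derivative of 14 (epimers at C4) | COc1cc([C@H]2OC(C(=O)O)[C@]3(OCc4ccccc4)[C@@H](c4ccc(OCc5ccccc5)c(OC)c4)OC(=O)[C@]23OCc2ccccc2)ccc1OCc1ccccc1
F3 | step 7 | 2-thioxopyridin-1(2H)-yl ester (Barton ester) of F2 | COc1cc([C@H]2OC(C(=O)ON6C=CC=CC6=S)[C@]3(OCc4ccccc4)[C@@H](c4ccc(OCc5ccccc5)c(OC)c4)OC(=O)[C@]23OCc2ccccc2)ccc1OCc1ccccc1
F4 | step 9 | diol from reductive opening of the lactone of 14: 3,4-bis(benzyloxy)-2-aryl-4-[(R)-aryl(hydroxy)methyl]-3-(hydroxymethyl)tetrahydrofuran, aryl = 4-(benzyloxy)-3-methoxyphenyl | COc1cc([C@H]2OC[C@](OCc3ccccc3)([C@H](O)c3ccc(OCc4ccccc4)c(OC)c3)[C@@]2(CO)OCc2ccccc2)ccc1OCc1ccccc1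
F5 | step 9 | primary mono(4-methylbenzenesulfonate) of F4 | COc1cc([C@H]2OC[C@](OCc3ccccc3)([C@H](O)c3ccc(OCc4ccccc4)c(OC)c3)[C@@]2(COS(=O)(=O)c3ccc(C)cc3)OCc2ccccc2)ccc1OCc1ccccc1
F0 | step 10 | none | none
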